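Count the target's half-life first. We must decide what to expect of a higher charge at the asked time, so we need to know what the flat stretch in the target readings means.

| flask | substrate | partner | remark | time |
|---|---|---|---|---|
| Tuesday's | 0.0024 M | 1.05 equiv | run made earlier |  |
| Saturday's | 0.026 M | 1.05 equiv | run made earlier |  |
| beta | 0.025 M | 1.05 equiv |  | 40 min |
| gamma | 0.0040 M | 1.05 equiv |  | 40 min |
| zeta | 0.030 M | 1.05 equiv |  | 40 min |
| eta | 0.015 M | 1.05 equiv |  | 40 min |

| run | time / min | target / % | substrate / % |
|---|---|---|---|
| Tuesday's | 2.50 | 0.7 | 93.7 |
| Tuesday's | 4.00 | 3.3 | 88.5 |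
| Tuesday's | 6.00 | 4.4 | 83.9 |
| Tuesday's | 10.0 | 5.5 | 75.2 |
| Tuesday's | 15.0 | 9.2 | 66.3 |
| Tuesday's | 30.0 | 9.0 | 47.8 |
| Saturday's | 2.50 | 20.3 | 73.1 |
| Saturday's | 4.00 | 28.5 | 62.8 |
| Saturday's | 6.00 | 36.1 | 53.2 |
| Saturday's | 10.0 | 41.1 | 40.2 |
| Saturday's | 15.0 | 43.1 | 34.2 |
| Saturday's | 30.0 | 41.5 | 19.7 |

(scatter of a reading: 1 percentage point)

- the flasks put in order of amount of target, in percent of the substrate charged, best first, at 40 min (beta / gamma / zeta / eta)
- the amount of target, in percent of the substrate charged of the flask you put first, at 40 min
- the amount of target, in percent of the substrate charged of the flask you put last, at 40 min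

- the numbers in the tables scatter with a standard deviation of 1 percentage point
- in a conversion other conformer counts as not yet reacted

At 4.00 min Saturday's run holds ten times the target of Tuesday's, so a higher c(substrate) helps early. Between 15.0 min and 30.0 min Saturday's substrate falls at 0.0368 min⁻¹ and Tuesday's at 0.0218 min⁻¹. Saturday's charge being ten times Tuesday's, we take Tuesday's pace as the leak to other conformer, so 40.7% of Saturday's loss in this stretch goes to target, less than the 75.5% of its first reading. Saturday's substrate falls by 15 percentage points here, so at that share about 5.9 points of target should appear, yet the reading goes from 43.1% to 41.5%. We read this as a balance, not a stop: about 7.5 points was used up from a mean of 42.3%. So we carry 58.6 min, a reading with the scatter on it: the target half-life, the time in which this loss by itself halves the target standing.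

From Saturday's last reading to the asked time, that loss costs 4.6 points. Substrate falling at its last pace repays 2.5 points, which is less. At Saturday's strength we therefore expect about 39.3%, below the plateau, and we would still rank the flasks by c(substrate).

The forecast gives zeta > beta > eta > gamma and calls the target at the asked time “essentially the plateau”, with 45% first and 14% last.

The flasks give zeta > beta > eta > gamma, with 35.3% for zeta and 14.0% for gamma; beta's 33.4% lies below our 39.3%.

    partner ⇌ dormant form (K = 2.70, k = 0.0400 min⁻¹)
    substrate + partner → target (k = 4.80 M⁻¹ min⁻¹)
    target ⇌ isomer of the product B (K = 17.0, k = 0.0170 min⁻¹)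
    partner + other conformer → isomer of the product A (k = 23.0 M⁻¹ min⁻¹)
    substrate ⇌ other conformer (K = 2.90, k = 0.0200 min⁻¹)

In gamma at 40.0 min, target is made at half the rate at which it is used up, a ratio of 0.488. Gamma read at 1.5 h holds 8.15%, against the 7.74% that the half-life gives with no making.

The readings were generated by integration for substances that don't exist; the scatter is artificial.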